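**Assumptions:** Guaiane numbering (C1–C15) is used for atom labels. (R)-4-Benzyloxazolidin-2-one is treated as a recoverable auxiliary reagent; none of its atoms reach the target.

## Retrosynthetic overview

1. Torilin ⇒ acyclic 1,8-enyne diester 20 by an intramolecular Pauson–Khand reaction. The cyclopentenone and the seven-membered ring form together in the last step (C1–C5, C2–C3, C3–C4); no ring exists before it.
2. 20 ⇒ alcohol 15 by angeloylation (O-8), desilylation and acetylation (O-11).
3. 15 ⇒ late C8–C9 union of the C5 homoallyl iodide 6 (as its organocerium) with the C9 α-chiral ynal 14, under Felkin–Anh control.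
4. 6 ⇐ (S)-Roche ester (supplies C10). 14 ⇐ Evans deconjugative alkylation of a senecioyl imide with 1-bromobut-2-yne (sets C7), then hydration of the isopropenyl group (C11–OH).
5. The angeloyl unit is prepared separately as a mixed anhydride and attached after the coupling.

## Route

### Fragment A (C9, C10, C14, C1, C2)

**Step 1**
Reactants: 1, methyl (S)-3-hydroxy-2-methylpropanoate
Product: 2, methyl (S)-3-[(tert-butyldimethylsilyl)oxy]-2-methylpropanoate
Conditions: TBSCl, imidazole, DMF, 0 °C → rt
Reagents that add atoms: TBSCl, CC(C)(C)[Si](C)(C)Cl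
Why: Silyl protection of the primary alcohol; the stereocentre (future C10) is untouched.

**Step 2**
Reactants: 2
Product: 3, (S)-3-[(tert-butyldimethylsilyl)oxy]-2-methylpropanal
Conditions: DIBAL-H (1.05 equiv), CH2Cl2, −78 °C; Rochelle salt work-up; used crude
Reagents that add atoms: none
Why: Partial ester reduction through the aluminium hemiacetal, which is stable at −78 °C; immediate use avoids α-epimerisation.

**Step 3**
Reactants: 3
Product: 4, (R)-tert-butyldimethyl[(2-methylbut-3-en-1-yl)oxy]silane
Conditions: Ph3PCH3Br, KHMDS, THF, −78 → 0 °C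
Reagents that add atoms: methyltriphenylphosphonium bromide, C[P+](c1ccccc1)(c1ccccc1)c1ccccc1.[Br-] (supplies the CH2 that becomes C2)
Why: Wittig methylenation with a pre-formed ylide at low temperature; the descriptor changes from S to R only through CIP priorities.

**Step 4**
Reactants: 4
Product: 5, (R)-2-methylbut-3-en-1-ol
Conditions: TBAF, Et2O, rt; careful distillation (volatile)
Reagents that add atoms: none
Why: Fluoride desilylation.

**Step 5**
Reactants: 5
Product: 6, (R)-4-iodo-3-methylbut-1-ene
Conditions: PPh3, I2, imidazole, CH2Cl2, 0 °C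
Reagents that add atoms: iodine, II
Why: Appel-type iodination at the primary carbon, not at the stereocentre.

### Fragment B (C4–C8, C11–C13, C15)

**Step 6**
Reactants: 7, 3-methylbut-2-enoyl chloride
Product: 8, (R)-4-benzyl-3-(3-methylbut-2-enoyl)oxazolidin-2-one
Conditions: (R)-4-benzyloxazolidin-2-one, n-BuLi, THF, −78 °C; then 7
Reagents that add atoms: (R)-4-benzyloxazolidin-2-one, O=C1OC[C@@H](Cc2ccccc2)N1 (auxiliary, removed in step 8)
Why: N-acylation of the lithiated Evans auxiliary.

**Step 7**
Reactants: 8; 9, 1-bromobut-2-yne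
Product: 10, (R)-4-benzyl-3-[(2R)-2-(prop-1-en-2-yl)hex-4-ynoyl]oxazolidin-2-one
Conditions: NaHMDS, THF, −78 °C; then 9, −78 → −45 °C; cold AcOH quench
Reagents that add atoms: none
Why: Evans asymmetric alkylation of the chelated Z(O)-sodium dienolate; the propargylic bromide attacks the α-carbon anti to the benzyl group, giving 2R (future C7) and leaving a deconjugated isopropenyl group.

**Step 8**
Reactants: 10
Product: 11, (R)-2-(prop-1-en-2-yl)hex-4-yn-1-ol
Conditions: LiBH4, MeOH (1 equiv), Et2O, 0 °C
Reagents that add atoms: none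
Why: Reductive removal of the auxiliary (recovered); the stereocentre is not enolised.

**Step 9**
Reactants: 11
Product: 12, (S)-2-(but-2-yn-1-yl)-3-methylbutane-1,3-diol
Conditions: Co(acac)2 (20 mol %), PhSiH3, O2 (1 atm), THF, rt; aq. Na2S2O3
Reagents that add atoms: dioxygen, O=O
Why: Mukaiyama (HAT) Markovnikov hydration of the 1,1-disubstituted alkene gives the C11 tertiary alcohol; the dialkyl alkyne is a poor HAT acceptor and is left intact.

**Step 10**
Reactants: 12
Product: 13, (S)-2-(but-2-yn-1-yl)-3-methyl-1,3-bis[(triethylsilyl)oxy]butane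
Conditions: TESOTf, 2,6-lutidine, CH2Cl2, −78 → 0 °C
Reagents that add atoms: TESOTf, CC[Si](CC)(CC)OS(=O)(=O)C(F)(F)F
Why: Silylation of both hydroxyls; the triflate is needed for the tertiary one.

**Step 11**
Reactants: 13
Product: 14, (R)-2-(but-2-yn-1-yl)-3-methyl-3-[(triethylsilyl)oxy]butanal
Conditions: (COCl)2, DMSO, CH2Cl2, −78 → −40 °C; then Et3N; used at once
Reagents that add atoms: none
Why: Swern conditions cleave and oxidise the primary TES ether selectively; the tertiary TES ether is inert.

### Coupling and endgame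

**Step 12**
Reactants: 6; 14
Product: 15, (3S,5R,6S)-3-methyl-6-{2-[(triethylsilyl)oxy]propan-2-yl}dec-1-en-8-yn-5-ol
Conditions: 6, t-BuLi (2 equiv), Et2O/pentane, −78 °C; CeCl3, THF, −78 °C; then 14, −78 °C; AcOH quench at −78 °C
Reagents that add atoms: none
Why: Felkin–Anh addition of the weakly basic organocerium to the α-chiral aldehyde; attack anti to the bulky, non-chelating CMe2OTES group sets C8 as 5R, and the minor epimer is separated.

**Step 13**
Reactants: 16, angelic acid [(Z)-2-methylbut-2-enoic acid]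
Product: 17, angelic 2,4,6-trichlorobenzoic anhydride
Conditions: 2,4,6-trichlorobenzoyl chloride, Et3N, toluene, rt
Reagents that add atoms: 2,4,6-trichlorobenzoyl chloride, O=C(Cl)c1c(Cl)cc(Cl)cc1Cl
Why: Mixed-anhydride (Yamaguchi-type) activation that does not isomerise the Z-alkene.

**Step 14**
Reactants: 15; 17
Product: 18, (3S,5R,6S)-3-methyl-6-{2-[(triethylsilyl)oxy]propan-2-yl}dec-1-en-8-yn-5-yl (Z)-2-methylbut-2-enoate
Conditions: toluene, 80 °C (no DMAP)
Reagents that add atoms: none
Why: Yamaguchi-type acylation at the less hindered angeloyl carbonyl; neutral conditions avoid angelate-to-tiglate isomerisation and 1,3-silyl migration.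

**Step 15**
Reactants: 18
Product: 19, (3S,5R,6S)-6-(2-hydroxypropan-2-yl)-3-methyldec-1-en-8-yn-5-yl (Z)-2-methylbut-2-enoate
Conditions: HF·pyridine, THF/pyridine, 0 °C → rt
Reagents that add atoms: none
Why: Fluoride cleavage of the tertiary TES ether; ester, alkyne and alkene are unaffected.

**Step 16**
Reactants: 19
Product: 20, (3S,5R,6S)-6-(2-acetoxypropan-2-yl)-3-methyldec-1-en-8-yn-5-yl (Z)-2-methylbut-2-enoate
Conditions: Ac2O, Sc(OTf)3 (2 mol %), MeCN, −20 °C
Reagents that add atoms: acetic anhydride, CC(=O)OC(C)=O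
Why: Lewis-acid-catalysed acetylation of the tertiary alcohol at low temperature, avoiding nucleophilic catalysts that isomerise the angelate.

**Step 17**
Reactants: 20
Product: 21, torilin, (5S,6R,8S,8aR)-5-(2-acetoxypropan-2-yl)-3,8-dimethyl-2-oxo-1,2,4,5,6,7,8,8a-octahydroazulen-6-yl (Z)-2-methylbut-2-enoate
Conditions: Co2(CO)8 (1.1 equiv), CH2Cl2, rt; then n-BuSMe, 1,2-dichloroethane, 83 °C, 0.005 M
Reagents that add atoms: dicobalt octacarbonyl as CO source, [C-]#[O+] (becomes C3=O)
Why: Intramolecular Pauson–Khand [2+2+1] of the 1,8-enyne forms both rings with the enone at C4=C5. C1 is set by substrate control (C10 methyl pseudo-equatorial, H-1 anti to H-10); it is γ to the enone, so the expected more stable trans arrangement can also be reached by mild base equilibration.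

## Compound list

1 | methyl (S)-3-hydroxy-2-methylpropanoate | COC(=O)[C@@H](C)CO | starting material
2 | methyl (S)-3-[(tert-butyldimethylsilyl)oxy]-2-methylpropanoate | COC(=O)[C@@H](C)CO[Si](C)(C)C(C)(C)C | intermediate
3 | (S)-3-[(tert-butyldimethylsilyl)oxy]-2-methylpropanal | O=C[C@@H](C)CO[Si](C)(C)C(C)(C)C | intermediate
4 | (R)-tert-butyldimethyl[(2-methylbut-3-en-1-yl)oxy]silane | C=C[C@@H](C)CO[Si](C)(C)C(C)(C)C | intermediate
5 | (R)-2-methylbut-3-en-1-ol | C=C[C@@H](C)CO | intermediate
6 | (R)-4-iodo-3-methylbut-1-ene | C=C[C@@H](C)CI | intermediate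
7 | 3-methylbut-2-enoyl chloride | CC(C)=CC(=O)Cl | starting material
8 | (R)-4-benzyl-3-(3-methylbut-2-enoyl)oxazolidin-2-one | CC(C)=CC(=O)N1[C@H](Cc2ccccc2)COC1=O | intermediate
9 | 1-bromobut-2-yne | CC#CCBr | starting material
10 | (R)-4-benzyl-3-[(2R)-2-(prop-1-en-2-yl)hex-4-ynoyl]oxazolidin-2-one | CC#CC[C@H](C(C)=C)C(=O)N1[C@H](Cc2ccccc2)COC1=O | intermediate
11 | (R)-2-(prop-1-en-2-yl)hex-4-yn-1-ol | CC#CC[C@H](C(C)=C)CO | intermediate
12 | (S)-2-(but-2-yn-1-yl)-3-methylbutane-1,3-diol | CC#CC[C@H](C(C)(C)O)CO | intermediate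
13 | (S)-2-(but-2-yn-1-yl)-3-methyl-1,3-bis[(triethylsilyl)oxy]butane | CC#CC[C@H](C(C)(C)O[Si](CC)(CC)CC)CO[Si](CC)(CC)CC | intermediate
14 | (R)-2-(but-2-yn-1-yl)-3-methyl-3-[(triethylsilyl)oxy]butanal | CC#CC[C@H](C(C)(C)O[Si](CC)(CC)CC)C=O | intermediate
15 | (3S,5R,6S)-3-methyl-6-{2-[(triethylsilyl)oxy]propan-2-yl}dec-1-en-8-yn-5-ol | C=C[C@@H](C)C[C@@H](O)[C@H](CC#CC)C(C)(C)O[Si](CC)(CC)CC | intermediate
16 | angelic acid, (Z)-2-methylbut-2-enoic acid | C/C=C(/C)C(=O)O | starting material
17 | angelic 2,4,6-trichlorobenzoic anhydride | C/C=C(/C)C(=O)OC(=O)c1c(Cl)cc(Cl)cc1Cl | intermediate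
18 | (3S,5R,6S)-3-methyl-6-{2-[(triethylsilyl)oxy]propan-2-yl}dec-1-en-8-yn-5-yl (Z)-2-methylbut-2-enoate | C=C[C@@H](C)C[C@@H](OC(=O)C(\C)=C/C)[C@H](CC#CC)C(C)(C)O[Si](CC)(CC)CC | intermediate
19 | (3S,5R,6S)-6-(2-hydroxypropan-2-yl)-3-methyldec-1-en-8-yn-5-yl (Z)-2-methylbut-2-enoate | C=C[C@@H](C)C[C@@H](OC(=O)C(\C)=C/C)[C@H](CC#CC)C(C)(C)O | intermediate
20 | (3S,5R,6S)-6-(2-acetoxypropan-2-yl)-3-methyldec-1-en-8-yn-5-yl (Z)-2-methylbut-2-enoate | C=C[C@@H](C)C[C@@H](OC(=O)C(\C)=C/C)[C@H](CC#CC)C(C)(C)OC(C)=O | intermediate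
21 | torilin, (1R,7S,8R,10S)-11-acetoxy-8-angeloyloxyguai-4-en-3-one | C/C=C(/C)C(=O)O[C@@H]1C[C@H](C)[C@H]2CC(=O)C(C)=C2C[C@@H]1C(C)(C)OC(C)=O | target

## Summary

**Total step count:** 17 (fragment A, 5; fragment B, 6; angeloyl donor, 1; coupling and endgame, 5).

**Longest linear sequence:** 11 steps (7 → 8 → 10 → 11 → 12 → 13 → 14 → 15 → 18 → 19 → 20 → 21), which is 65% of the total.

**Steps most likely to fail, with fallbacks:**

1. **Step 17, Pauson–Khand closure of a seven-membered ring.** This is the least precedented step: flexible 1,8-enynes cyclise far less readily than 1,6- or 1,7-enynes, and a modest yield is the realistic expectation. Fallback: build the rings stepwise from the same enyne. Ring-closing enyne metathesis gives the 1-isopropenylcycloheptene; selective cleavage of the exocyclic alkene gives the acetylcycloheptene; ethynyl addition and acetylation, then a Pd(II)- or Au(I)-catalysed Rautenstrauch rearrangement, give the same 2-methylcyclopent-2-enone.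

2. **Step 12, Felkin-controlled fragment union.** The diastereomer ratio at C8 is not guaranteed, and aldehyde 14 can epimerise or eliminate. Fallback: form C7–C8 under reagent control instead. An Evans syn-aldol between (S)-3-methylpent-4-enal (from 5 by cyanide homologation) and (S)-4-benzyl-3-(hex-4-ynoyl)oxazolidin-2-one gives the 7S,8R adduct; the imide carbonyl is then converted to CMe2OH with MeMgBr via the methyl ester.

3. **Step 7, deconjugative α-alkylation.** Risks are α versus γ selectivity, reconjugation and the diastereomer ratio. Fallback: start from 3-hydroxy-3-methylbutanoic acid, make its O-TES (R)-oxazolidinone imide and alkylate that enolate with 9. This carries the tertiary oxygen from the start, removes the hydration step, and reduction then oxidation of the imide gives 14 directly.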